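The constants used here were set for the occasion.

in all of them: J 0.050 M; time 15 min

| run | D | E | temperature | remark |
|---|---|---|---|---|
| ash | 0.250 M | 0.100 M | 80 °C | everything together at the start |
| alder | 0.250 M | 0.100 M |  | everything together at the start at 60 °C, warmed to 80 °C at 12 min |
| birch | 0.250 M (fed, over 12 min) | 0.100 M | 80 °C | all else is in the flask from the start; the feed brings no volume worth counting |
| larch | 0.250 M | 0.100 M (fed, over 12 min) |  | the addition at 60 °C, then warmed to 80 °C; the feed brings no volume worth counting |

    J + E → J.E (k1 = 0.0012 M⁻¹ s⁻¹, Ea1 = 67.0 kJ mol⁻¹)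
    J + D → J.D (k2 = 0.0019 M⁻¹ s⁻¹, Ea2 = 57.0 kJ mol⁻¹)
    E + J.D ⇌ E.J.D (K3 = 24 M⁻¹, k3 = 0.0023 M⁻¹ s⁻¹, Ea3 = 80.0 kJ mol⁻¹, ΔH3 = −37.0 kJ mol⁻¹)
    D + E.J.D → Z (k4 = 9.9 × 10⁻⁴ M⁻¹ s⁻¹, Ea4 = 84.0 kJ mol⁻¹)
    (constants at 80 °C)

- the constants hold at 80 °C; other temperatures follow from the activation energies and enthalpies

- the flask that comes out highest in share of E.J.D in E.J.D plus J.E, or "all alike" when all lie within 1.5 percentage points (ash / alder / birch / larch / all alike)
- share of E.J.D in E.J.D plus J.E at the end, ash
- share of E.J.D in E.J.D plus J.E at the end, alder
- share of E.J.D in E.J.D plus J.E at the end, birch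
- share of E.J.D in E.J.D plus J.E at the end, larch

- We decide to count turnovers first, in ash, and to ask how many chances each step has had by the end.
- The capture count is 0.207, the forward rate constant of the step E + J.D → E.J.D, times [E] as charged, times the time. Holding [E] at its charge makes this capture pseudo-first-order in J.D.
- J splits at the start: with [D] and [E] as charged, it goes to J.D 3.96 times as fast as to J.E.
- We take J.D and J.E as growing roughly in a straight line, so the mean J.D over the run is its end amount over 2. E.J.D over J.E is therefore the flow ratio times the capture count over 2, which gives 0.410, a share of 29.1 %.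
- The weak link is that this count keeps every E.J.D formed, whereas the scheme removes E.J.D by D and by the back step. Their loss count, reckoned like the capture count, is 0.309.
- The loss to D should stay modest, since the half-life of E.J.D by that step alone, with [D] as charged, 47 min, is longer than the time.
- E.J.D growing with the square of time has a mean age of 5.00 min, so we multiply by one minus the loss count over 3. The ratio becomes 0.367, and we commit to a share of 26.9 % for ash.
- Alder, with its cold stretch, counts 0.0737 captures, fewer than ash. Birch keeps the capture count of ash, but its D comes late, and larch shares the cold stretch of alder. We expect ash on top, but this is a judgement, and we reckon no share for the other flasks.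
- The forecast named ash, with 26 % for ash, 15 % for alder, 13 % for birch and 18 % for larch, holding of E.J.D that “the cold hold in alder and larch and the late arrival of D in birch all hold it back”.
- The simulation puts ash highest at 26.6 %, against our 26.9 %, followed by larch at 18.2 %, alder at 14.8 % and birch at 12.7 %.
- Ash repeated at 65 °C, with amounts and time held, takes the same reckoning with each constant moved by its activation energy, and the back step by the enthalpy as well. The capture count falls to 0.0618, the flow ratio rises to 4.60, and the loss count falls to 0.0773. E.J.D over J.E comes to 0.139, a share of 12.2 %. That flask gives 12.2 %, with E.J.D at 0.485 % and J.E at 3.49 % of the J charged.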